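**Retrosynthetic overview**
- The 1(10)-oxirane is installed last by peracid epoxidation of the macrocyclic 1(10)E,4Z-diene; the C3 benzoate comes from the 3S allylic alcohol, obtained by oxidation and CBS reduction of the ring-closure carbinol.
- The ten-membered ring is closed at C3–C4 by a Ni/Cr-mediated (Nozaki–Hiyama–Kishi) addition of a (Z)-alkenyl iodide to an aldehyde.
- The C8 ester is made by Mitsunobu inversion with (2R,3S)-2,3-dimethyloxirane-2-carboxylic acid (fragment C, from tiglic acid by Sharpless epoxidation).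
- Key coupling: Zn-Barbier allylation (C7–C8) of bromobutenolide fragment A (C4–C7, C11–C13, C15) with aldehyde fragment B (C1–C3, C8–C10, C14), which creates the trans α-methylene-γ-lactone.
- Ring order: butenolide (RCM, fragment A), then α-methylene lactone (coupling), then carbocycle (NHK), then 1(10)-oxirane; the side-chain oxirane arrives preformed.

Assumption: the target is read as (1R,3S,6R,7R,8R,10R), 4Z, with a (2R,3S)-2,3-dimethyloxirane-2-carboxylate (cis-dimethyl, tiglate-derived); germacrane numbering (C1–C15, lactone C12–O–C6) is used in the explanations.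

**Route**

Step 1
Reactants: 1 (E)-but-2-enal; 2 prop-1-yn-1-ylmagnesium bromide
Product: 3 rac-(E)-hept-2-en-5-yn-4-ol
Conditions: THF, −78 → 0 °C; aq. NH4Cl
Reagents that add atoms: none
Why: 1,2-addition of an alkynyl Grignard reagent to the enal carbonyl; the carbinol centre is racemic at this stage.

Step 2
Reactants: 3 rac-(E)-hept-2-en-5-yn-4-ol
Product: 4 (4S,2E)-hept-2-en-5-yn-4-ol
Conditions: Ti(OiPr)4 (15 mol%), L-(+)-DIPT (18 mol%), t-BuOOH (0.6 equiv), 4 Å MS, CH2Cl2, −20 °C, about 55% conversion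
Reagents that add atoms: none
Why: Sharpless kinetic resolution, in which the L-(+)-tartrate titanium complex epoxidises the 4R enantiomer of this (E)-alkenyl carbinol much faster, so the 4S alcohol is recovered in high ee (at most 50% yield).

Step 3
Reactants: 4 (4S,2E)-hept-2-en-5-yn-4-ol
Product: 6 (4S,2E,5Z)-6-iodohepta-2,5-dien-4-ol, via cyclic alkenylaluminate 5 (not isolated)
Conditions: NaAlH2(OCH2CH2OMe)2, THF, 0 °C → rt; EtOAc; I2, −78 °C
Reagents that add atoms: iodine, II
Why: hydroxyl-directed trans-hydroalumination of the propargylic alcohol puts Al on the distal alkyne carbon cis to the carbinol, and iodinolysis with retention gives the (Z)-iodoalkene without touching the stereocentre.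

Step 4
Reactants: 6 (4S,2E,5Z)-6-iodohepta-2,5-dien-4-ol; 7 2-(bromomethyl)prop-2-enoic acid
Product: 9 (4S,2E,5Z)-6-iodohepta-2,5-dien-4-yl 2-(bromomethyl)prop-2-enoate, via acid chloride 8 (not isolated)
Conditions: 7, (COCl)2, DMF (cat.), CH2Cl2, 0 °C → rt; then 6, 2,6-lutidine, CH2Cl2, −20 °C
Reagents that add atoms: none
Why: O-acylation through the acid chloride with a hindered base avoids SN2' attack on the allylic bromide and leaves the C–O stereocentre unchanged.

Step 5
Reactants: 9 (4S,2E,5Z)-6-iodohepta-2,5-dien-4-yl 2-(bromomethyl)prop-2-enoate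
Product: 10 (5S)-3-(bromomethyl)-5-[(1Z)-2-iodoprop-1-en-1-yl]furan-2(5H)-one (fragment A)
Conditions: second-generation Grubbs catalyst RuCl2(=CHPh)(PCy3)(H2IMes) (5 mol%), toluene (5 mM), 60 °C
Reagents that add atoms: none
Why: ring-closing metathesis between the propenyl group and the 2-substituted acrylate closes the butenolide with loss of propene, while the trisubstituted iodoalkene is inert to the ruthenium carbene.

Step 6
Reactants: 11 but-3-yn-1-ol
Product: 12 (but-3-yn-1-yloxy)(tert-butyl)dimethylsilane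
Conditions: TBSCl, imidazole, CH2Cl2, rt
Reagents that add atoms: tert-butyldimethylsilyl chloride, CC(C)(C)[Si](C)(C)Cl
Why: silylation of the primary alcohol so that the alkoxide does not interfere in the carboalumination and the two chain ends stay differentiated.

Step 7
Reactants: 12 (but-3-yn-1-yloxy)(tert-butyl)dimethylsilane; 13 oxirane
Product: 16 (3E)-6-[(tert-butyldimethylsilyl)oxy]-4-methylhex-3-en-1-ol, via alkenylalane 14 (not isolated), via lithium alanate 15 (not isolated)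
Conditions: AlMe3, Cp2ZrCl2 (20 mol%), CH2Cl2, 0 °C → rt; n-BuLi, THF, −78 °C; oxirane, −78 → 0 °C
Reagents that add atoms: trimethylaluminium, C[Al](C)C
Why: Negishi zirconium-catalysed syn-carboalumination gives the (E)-2-methylalkenylalane regio- and stereoselectively, and its ate complex opens ethylene oxide with retention of the alkene geometry (sets the 1(10)E alkene).

Step 8
Reactants: 16 (3E)-6-[(tert-butyldimethylsilyl)oxy]-4-methylhex-3-en-1-ol
Product: 17 tert-butyl{[(3E)-6-[(4-methoxyphenyl)methoxy]-3-methylhex-3-en-1-yl]oxy}dimethylsilane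
Conditions: NaH, PMBCl, Bu4NI (cat.), THF/DMF, 0 °C → rt
Reagents that add atoms: 4-methoxybenzyl chloride, COc1ccc(CCl)cc1
Why: Williamson etherification gives a C3–O protecting group orthogonal to the silyl ether.

Step 9
Reactants: 17 tert-butyl{[(3E)-6-[(4-methoxyphenyl)methoxy]-3-methylhex-3-en-1-yl]oxy}dimethylsilane
Product: 18 (3E)-6-[(4-methoxyphenyl)methoxy]-3-methylhex-3-en-1-ol
Conditions: Bu4NF, THF, 0 °C → rt
Reagents that add atoms: none
Why: fluoride-induced desilylation frees the C8 hydroxyl and leaves the PMB ether intact.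

Step 10
Reactants: 18 (3E)-6-[(4-methoxyphenyl)methoxy]-3-methylhex-3-en-1-ol
Product: 19 (3E)-6-[(4-methoxyphenyl)methoxy]-3-methylhex-3-enal (fragment B)
Conditions: Dess–Martin periodinane, NaHCO3, CH2Cl2, 0 °C; used at once
Reagents that add atoms: none
Why: buffered Dess–Martin oxidation gives the β,γ-unsaturated aldehyde without migration of the alkene into conjugation.

Step 11
Reactants: 20 (E)-2-methylbut-2-enoic acid (tiglic acid)
Product: 21 (E)-2-methylbut-2-en-1-ol
Conditions: LiAlH4, Et2O, 0 °C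
Reagents that add atoms: none
Why: hydride reduction of the acid to the allylic alcohol with the E alkene untouched.

Step 12
Reactants: 21 (E)-2-methylbut-2-en-1-ol
Product: 22 [(2S,3S)-2,3-dimethyloxiran-2-yl]methanol
Conditions: Ti(OiPr)4 (10 mol%), L-(+)-DET (12 mol%), t-BuOOH, 4 Å MS, CH2Cl2, −20 °C
Reagents that add atoms: tert-butyl hydroperoxide, CC(C)(C)OO
Why: Sharpless asymmetric epoxidation, in which the L-(+)-tartrate complex delivers oxygen to the alkene face that gives the (2S,3S) epoxy alcohol and so sets both oxirane centres of the side chain.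

Step 13
Reactants: 22 [(2S,3S)-2,3-dimethyloxiran-2-yl]methanol
Product: 23 (2R,3S)-2,3-dimethyloxirane-2-carboxylic acid (fragment C)
Conditions: RuCl3 (2 mol%), NaIO4, MeCN/CCl4/H2O, rt
Reagents that add atoms: sodium periodate, [Na+].[O-]I(=O)(=O)=O; water, O
Why: RuO4 oxidation takes the primary alcohol to the acid without opening the oxirane; the C2 descriptor changes from S to R only through CIP priorities.

Step 14
Reactants: 10 (5S)-3-(bromomethyl)-5-[(1Z)-2-iodoprop-1-en-1-yl]furan-2(5H)-one; 19 (3E)-6-[(4-methoxyphenyl)methoxy]-3-methylhex-3-enal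
Product: 25 (4R,5S)-4-[(1S,3E)-1-hydroxy-6-[(4-methoxyphenyl)methoxy]-3-methylhex-3-en-1-yl]-5-[(1Z)-2-iodoprop-1-en-1-yl]-3-methylideneoxolan-2-one, via allylzinc bromide 24 (not isolated)
Conditions: Zn dust, THF/sat. aq. NH4Cl, 0 °C → rt
Reagents that add atoms: none
Why: Barbier allylation through a chair Zimmerman–Traxler transition state, in which the exocyclic allylzinc reacts at its ring carbon anti to the C6 substituent (6,7-trans, 7R) and its E-type geometry gives the 7,8-anti carbinol (8S), deliberately the C8 epimer of the target.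

Step 15
Reactants: 25 (the 8S alcohol from step 14); 23 (2R,3S)-2,3-dimethyloxirane-2-carboxylic acid
Product: 26 (1R,3E)-1-[(2S,3R)-2-[(1Z)-2-iodoprop-1-en-1-yl]-4-methylidene-5-oxooxolan-3-yl]-6-[(4-methoxyphenyl)methoxy]-3-methylhex-3-en-1-yl (2R,3S)-2,3-dimethyloxirane-2-carboxylate
Conditions: PPh3, DIAD (betaine preformed), THF, 0 °C → rt
Reagents that add atoms: none
Why: Mitsunobu esterification, in which SN2 displacement of the alkoxyphosphonium by the carboxylate of 23 (pKa about 3.5) inverts C8 to the required 8R ester and brings in the two oxirane centres unchanged.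

Step 16
Reactants: 26 (the PMB ether from step 15)
Product: 27 (1R,3E)-6-hydroxy-1-[(2S,3R)-2-[(1Z)-2-iodoprop-1-en-1-yl]-4-methylidene-5-oxooxolan-3-yl]-3-methylhex-3-en-1-yl (2R,3S)-2,3-dimethyloxirane-2-carboxylate
Conditions: DDQ, CH2Cl2/pH 7 buffer, 0 °C
Reagents that add atoms: none
Why: oxidative cleavage of the PMB ether under neutral conditions that spare the esters, the oxirane, the alkenyl iodide and the methylene lactone.

Step 17
Reactants: 27 (the primary alcohol from step 16)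
Product: 28 (1R,3E)-1-[(2S,3R)-2-[(1Z)-2-iodoprop-1-en-1-yl]-4-methylidene-5-oxooxolan-3-yl]-3-methyl-6-oxohex-3-en-1-yl (2R,3S)-2,3-dimethyloxirane-2-carboxylate
Conditions: Dess–Martin periodinane, NaHCO3, CH2Cl2, 0 °C; used at once
Reagents that add atoms: none
Why: buffered Dess–Martin oxidation gives the C3 aldehyde without shifting the 1(10)-alkene into conjugation.

Step 18
Reactants: 28 (the iodo aldehyde from step 17)
Product: 30 (6R,7R,8R)-8-[(2R,3S)-2,3-dimethyloxirane-2-carbonyl]oxy-3-hydroxygermacra-1(10)E,4Z,11(13)-trien-12,6-olide (both C3 epimers), via alkenylchromium dichloride 29 (not isolated)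
Conditions: CrCl2 (10 equiv), NiCl2 (5 mol%), DMSO/THF, 2 mM, slow addition, rt
Reagents that add atoms: none
Why: Nozaki–Hiyama–Kishi reaction, in which nickel-catalysed formation of the alkenylchromium with retention of the Z geometry and its chemoselective addition to the aldehyde at high dilution close the ten-membered ring; C3 is not controlled here and is corrected in steps 19 and 20.

Step 19
Reactants: 30 (the macrocyclic allylic alcohol, both C3 epimers)
Product: 31 (6R,7R,8R)-8-[(2R,3S)-2,3-dimethyloxirane-2-carbonyl]oxy-3-oxogermacra-1(10)E,4Z,11(13)-trien-12,6-olide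
Conditions: Dess–Martin periodinane, NaHCO3, CH2Cl2, 0 °C
Reagents that add atoms: none
Why: oxidation converges both C3 epimers on one (Z)-enone under conditions too mild to isomerise the β,γ-alkene.

Step 20
Reactants: 31 (the macrocyclic enone)
Product: 32 (3S,6R,7R,8R)-8-[(2R,3S)-2,3-dimethyloxirane-2-carbonyl]oxy-3-hydroxygermacra-1(10)E,4Z,11(13)-trien-12,6-olide
Conditions: (R)-2-methyl-CBS-oxazaborolidine (20 mol%), catecholborane, toluene, −78 °C
Reagents that add atoms: none
Why: Corey–Bakshi–Shibata reduction, in which the (R)-oxazaborolidine treats the α-methylalkenyl side as the large group and delivers hydride to the face that gives the 3S carbinol, 1,2-selectively at −78 °C.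

Step 21
Reactants: 32 (the 3S alcohol)
Product: 33 (3S,6R,7R,8R)-3-benzoyloxy-8-[(2R,3S)-2,3-dimethyloxirane-2-carbonyl]oxygermacra-1(10)E,4Z,11(13)-trien-12,6-olide
Conditions: BzCl, pyridine, DMAP (cat.), CH2Cl2, 0 °C → rt
Reagents that add atoms: benzoyl chloride, O=C(Cl)c1ccccc1
Why: acylation of the only free hydroxyl with retention at C3.

Step 22
Reactants: 33 (the macrocyclic benzoate)
Product: 34 (1R,3S,6R,7R,8R,10R)-3-benzoyloxy-1,10-epoxy-8-[(2R,3S)-2,3-dimethyloxirane-2-carbonyl]oxygermacra-4Z,11(13)-dien-12,6-olide (CNP0324463.5)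
Conditions: mCPBA, NaHCO3, CH2Cl2, 0 °C
Reagents that add atoms: meta-chloroperoxybenzoic acid, OOC(=O)c1cccc(Cl)c1
Why: Prilezhaev epoxidation, in which the 1(10)-alkene is the only electron-rich alkene (C4=C5 carries two allylic acyloxy groups, C11=C13 is conjugated) and is expected to be attacked from the outer face of the ring, giving the 1R,10R (1β,10α) oxirane stereospecifically from the E alkene.

**Compound list**
1 | (E)-but-2-enal | C/C=C/C=O | starting material
2 | prop-1-yn-1-ylmagnesium bromide | CC#C[Mg]Br | starting material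
3 | rac-(E)-hept-2-en-5-yn-4-ol | C/C=C/C(O)C#CC | intermediate
4 | (4S,2E)-hept-2-en-5-yn-4-ol | O[C@@H](/C=C/C)C#CC | intermediate
5 | sodium cyclic alkenylaluminate from 4 (oxaluminole ate complex, not isolated) | [Na+].C/C=C/[C@@H]1O[Al-](OCCOC)(OCCOC)C(C)=C1 | intermediate
6 | (4S,2E,5Z)-6-iodohepta-2,5-dien-4-ol | O[C@@H](/C=C/C)/C=C(/C)I | intermediate
7 | 2-(bromomethyl)prop-2-enoic acid | C=C(CBr)C(=O)O | starting material
8 | 2-(bromomethyl)prop-2-enoyl chloride (not isolated) | C=C(CBr)C(=O)Cl | intermediate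
9 | (4S,2E,5Z)-6-iodohepta-2,5-dien-4-yl 2-(bromomethyl)prop-2-enoate | C=C(CBr)C(=O)O[C@@H](/C=C/C)/C=C(/C)I | intermediate
10 | (5S)-3-(bromomethyl)-5-[(1Z)-2-iodoprop-1-en-1-yl]furan-2(5H)-one | O=C1O[C@H](/C=C(/C)I)C=C1CBr | intermediate
11 | but-3-yn-1-ol | C#CCCO | starting material
12 | (but-3-yn-1-yloxy)(tert-butyl)dimethylsilane | C#CCCO[Si](C)(C)C(C)(C)C | intermediate
13 | oxirane (ethylene oxide) | C1CO1 | starting material
14 | (E)-[4-(tert-butyldimethylsilyloxy)-2-methylbut-1-en-1-yl]dimethylalane (not isolated) | C[Al](C)/C=C(\C)CCO[Si](C)(C)C(C)(C)C | intermediate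
15 | lithium butyl[(E)-4-(tert-butyldimethylsilyloxy)-2-methylbut-1-en-1-yl]dimethylalanate (not isolated) | [Li+].CCCC[Al-](C)(C)/C=C(\C)CCO[Si](C)(C)C(C)(C)C | intermediate
16 | (3E)-6-[(tert-butyldimethylsilyl)oxy]-4-methylhex-3-en-1-ol | OCC/C=C(\C)CCO[Si](C)(C)C(C)(C)C | intermediate
17 | tert-butyl{[(3E)-6-[(4-methoxyphenyl)methoxy]-3-methylhex-3-en-1-yl]oxy}dimethylsilane | COc1ccc(COCC/C=C(\C)CCO[Si](C)(C)C(C)(C)C)cc1 | intermediate
18 | (3E)-6-[(4-methoxyphenyl)methoxy]-3-methylhex-3-en-1-ol | COc1ccc(COCC/C=C(\C)CCO)cc1 | intermediate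
19 | (3E)-6-[(4-methoxyphenyl)methoxy]-3-methylhex-3-enal | COc1ccc(COCC/C=C(\C)CC=O)cc1 | intermediate
20 | (E)-2-methylbut-2-enoic acid (tiglic acid) | C/C=C(\C)C(=O)O | starting material
21 | (E)-2-methylbut-2-en-1-ol | C/C=C(\C)CO | intermediate
22 | [(2S,3S)-2,3-dimethyloxiran-2-yl]methanol | OC[C@]1(C)O[C@H]1C | intermediate
23 | (2R,3S)-2,3-dimethyloxirane-2-carboxylic acid | OC(=O)[C@]1(C)O[C@H]1C | intermediate
24 | allylzinc bromide from 10 (not isolated) | Br[Zn]CC1=C[C@@H](/C=C(/C)I)OC1=O | intermediate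
25 | (4R,5S)-4-[(1S,3E)-1-hydroxy-6-[(4-methoxyphenyl)methoxy]-3-methylhex-3-en-1-yl]-5-[(1Z)-2-iodoprop-1-en-1-yl]-3-methylideneoxolan-2-one | C=C1C(=O)O[C@H](/C=C(/C)I)[C@H]1[C@@H](O)C/C(C)=C/CCOCc1ccc(OC)cc1 | intermediate
26 | (1R,3E)-1-[(2S,3R)-2-[(1Z)-2-iodoprop-1-en-1-yl]-4-methylidene-5-oxooxolan-3-yl]-6-[(4-methoxyphenyl)methoxy]-3-methylhex-3-en-1-yl (2R,3S)-2,3-dimethyloxirane-2-carboxylate | C=C1C(=O)O[C@H](/C=C(/C)I)[C@H]1[C@H](OC(=O)[C@]1(C)O[C@H]1C)C/C(C)=C/CCOCc1ccc(OC)cc1 | intermediate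
27 | 6-hydroxy analogue of 26 (PMB removed) | C=C1C(=O)O[C@H](/C=C(/C)I)[C@H]1[C@H](OC(=O)[C@]1(C)O[C@H]1C)C/C(C)=C/CCO | intermediate
28 | 6-oxo analogue of 27 (C3 aldehyde) | C=C1C(=O)O[C@H](/C=C(/C)I)[C@H]1[C@H](OC(=O)[C@]1(C)O[C@H]1C)C/C(C)=C/CC=O | intermediate
29 | alkenylchromium dichloride from 28 (not isolated) | C=C1C(=O)O[C@H](/C=C(/C)[Cr](Cl)Cl)[C@H]1[C@H](OC(=O)[C@]1(C)O[C@H]1C)C/C(C)=C/CC=O | intermediate
30 | (6R,7R,8R)-8-[(2R,3S)-2,3-dimethyloxirane-2-carbonyl]oxy-3-hydroxygermacra-1(10)E,4Z,11(13)-trien-12,6-olide, C3 epimer mixture | C=C1C(=O)O[C@@H]2/C=C(/C)C(O)C/C=C(\C)C[C@@H](OC(=O)[C@]3(C)O[C@H]3C)[C@@H]12 | intermediate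
31 | (6R,7R,8R)-8-[(2R,3S)-2,3-dimethyloxirane-2-carbonyl]oxy-3-oxogermacra-1(10)E,4Z,11(13)-trien-12,6-olide | C=C1C(=O)O[C@@H]2/C=C(/C)C(=O)C/C=C(\C)C[C@@H](OC(=O)[C@]3(C)O[C@H]3C)[C@@H]12 | intermediate
32 | (3S,6R,7R,8R)-8-[(2R,3S)-2,3-dimethyloxirane-2-carbonyl]oxy-3-hydroxygermacra-1(10)E,4Z,11(13)-trien-12,6-olide | C=C1C(=O)O[C@@H]2/C=C(/C)[C@@H](O)C/C=C(\C)C[C@@H](OC(=O)[C@]3(C)O[C@H]3C)[C@@H]12 | intermediate
33 | (3S,6R,7R,8R)-3-benzoyloxy-8-[(2R,3S)-2,3-dimethyloxirane-2-carbonyl]oxygermacra-1(10)E,4Z,11(13)-trien-12,6-olide | C=C1C(=O)O[C@@H]2/C=C(/C)[C@@H](OC(=O)c3ccccc3)C/C=C(\C)C[C@@H](OC(=O)[C@]3(C)O[C@H]3C)[C@@H]12 | intermediate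
34 | (1R,3S,6R,7R,8R,10R)-3-benzoyloxy-1,10-epoxy-8-[(2R,3S)-2,3-dimethyloxirane-2-carbonyl]oxygermacra-4Z,11(13)-dien-12,6-olide (CNP0324463.5) | C=C1C(=O)O[C@@H]2/C=C(/C)[C@@H](OC(=O)c3ccccc3)C[C@H]3O[C@]3(C)C[C@@H](OC(=O)[C@]3(C)O[C@H]3C)[C@@H]12 | target

**Step count**
Total steps: 22 (fragment A: steps 1–5; fragment B: steps 6–10; fragment C: steps 11–13; union and endgame: steps 14–22).
Longest linear sequence: 14 steps (steps 1–5 then 14–22; the fragment B branch, steps 6–10 then 14–22, is equally long).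

**Three steps most likely to fail, with fallbacks**

Step 15, Mitsunobu inversion at C8. The activated β-branched homoallylic carbinol may eliminate towards a conjugated diene instead of undergoing SN2. The fallback sets out from 25 and comes back at 26, and replaces SN2 inversion by an oxidation–reduction inversion. Compound 25 is oxidised (Dess–Martin periodinane, NaHCO3, CH2Cl2, 0 °C) to the C8 ketone (4S,5S)-5-[(1Z)-2-iodoprop-1-en-1-yl]-4-[(3E)-6-[(4-methoxyphenyl)methoxy]-3-methylhex-3-enoyl]-3-methylideneoxolan-2-one F1. F1 is used crude and reduced at −78 °C with (S)-2-methyl-CBS-oxazaborolidine and catecholborane (the branched C7 side is the large group) to the 8R alcohol (4R,5S)-4-[(1R,3E)-1-hydroxy-6-[(4-methoxyphenyl)methoxy]-3-methylhex-3-en-1-yl]-5-[(1Z)-2-iodoprop-1-en-1-yl]-3-methylideneoxolan-2-one F2. F2 is acylated with 23 with retention (EDC, DMAP cat., CH2Cl2) to give 26.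

Step 18, Nozaki–Hiyama–Kishi closure of the ten-membered ring. Oligomerisation, ring strain, or reduction of sensitive groups by divalent chromium may defeat it. The fallback sets out from 27 and comes back at 31, and closes the same C3–C4 bond as a ketone by intramolecular Stille acylation, which bypasses steps 17–19. The alkenyl iodide of 27 is stannylated with retention (Me3SnSnMe3, PdCl2(MeCN)2 cat., NMP, rt) to the (Z)-alkenylstannane alcohol (1R,3E)-6-hydroxy-3-methyl-1-[(2S,3R)-4-methylidene-5-oxo-2-[(1Z)-2-(trimethylstannyl)prop-1-en-1-yl]oxolan-3-yl]hex-3-en-1-yl (2R,3S)-2,3-dimethyloxirane-2-carboxylate F3. Buffered Dess–Martin oxidation gives the stannyl aldehyde F4 (the 6-oxo analogue of F3). Oxidation with NaClO2, NaH2PO4 and 2-methylbut-2-ene in t-BuOH/H2O gives the stannyl carboxylic acid F5 (the C3 acid). 1-Chloro-N,N,2-trimethylprop-1-en-1-amine converts F5 under neutral conditions into the acid chloride F6. F6 is cyclised without isolation (Pd2(dba)3, AsPh3, toluene, high dilution, 50 °C) to enone 31.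

Step 22, face selectivity of the final epoxidation. If the peracid attacks the 1(10)-alkene from the other face, the 1S,10S oxirane results. The fallback sets out from 33 and comes back at 34, and delivers the oxygen to the face opposite to electrophile approach by a halohydrin sequence. NBS in THF/H2O at 0 °C gives, by anti addition with water at the tertiary C10, the bromohydrin (1S,3S,6R,7R,8R,10R)-3-benzoyloxy-1-bromo-10-hydroxy-8-[(2R,3S)-2,3-dimethyloxirane-2-carbonyl]oxygermacra-4Z,11(13)-dien-12,6-olide F7. Ag2O in CH2Cl2 then closes the oxirane with inversion at C1 to give 34.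

**Further compounds**
F1 | step 15 | (4S,5S)-5-[(1Z)-2-iodoprop-1-en-1-yl]-4-[(3E)-6-[(4-methoxyphenyl)methoxy]-3-methylhex-3-enoyl]-3-methylideneoxolan-2-one | C=C1C(=O)O[C@H](/C=C(/C)I)[C@H]1C(=O)C/C(C)=C/CCOCc1ccc(OC)cc1
F2 | step 15 | (4R,5S)-4-[(1R,3E)-1-hydroxy-6-[(4-methoxyphenyl)methoxy]-3-methylhex-3-en-1-yl]-5-[(1Z)-2-iodoprop-1-en-1-yl]-3-methylideneoxolan-2-one | C=C1C(=O)O[C@H](/C=C(/C)I)[C@H]1[C@H](O)C/C(C)=C/CCOCc1ccc(OC)cc1
F3 | step 18 | (1R,3E)-6-hydroxy-3-methyl-1-[(2S,3R)-4-methylidene-5-oxo-2-[(1Z)-2-(trimethylstannyl)prop-1-en-1-yl]oxolan-3-yl]hex-3-en-1-yl (2R,3S)-2,3-dimethyloxirane-2-carboxylate | C=C1C(=O)O[C@H](/C=C(/C)[Sn](C)(C)C)[C@H]1[C@H](OC(=O)[C@]1(C)O[C@H]1C)C/C(C)=C/CCO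
F4 | step 18 | 6-oxo analogue of F3 (stannyl aldehyde) | C=C1C(=O)O[C@H](/C=C(/C)[Sn](C)(C)C)[C@H]1[C@H](OC(=O)[C@]1(C)O[C@H]1C)C/C(C)=C/CC=O
F5 | step 18 | carboxylic acid from F4 (stannyl acid) | C=C1C(=O)O[C@H](/C=C(/C)[Sn](C)(C)C)[C@H]1[C@H](OC(=O)[C@]1(C)O[C@H]1C)C/C(C)=C/CC(=O)O
F6 | step 18 | acid chloride from F5 | C=C1C(=O)O[C@H](/C=C(/C)[Sn](C)(C)C)[C@H]1[C@H](OC(=O)[C@]1(C)O[C@H]1C)C/C(C)=C/CC(=O)Cl
F7 | step 22 | (1S,3S,6R,7R,8R,10R)-3-benzoyloxy-1-bromo-10-hydroxy-8-[(2R,3S)-2,3-dimethyloxirane-2-carbonyl]oxygermacra-4Z,11(13)-dien-12,6-olide | C=C1C(=O)O[C@@H]2/C=C(/C)[C@@H](OC(=O)c3ccccc3)C[C@H](Br)[C@](C)(O)C[C@@H](OC(=O)[C@]3(C)O[C@H]3C)[C@@H]12
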